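## The problem

The target is a bibenzyl whose ring A is hexasubstituted: C1 carries the 2-(3-methoxyphenyl)ethyl chain, C3 a free hydroxyl, C5 a methoxyl, and C2, C4 and C6 each a 4-hydroxybenzyl group. Five benzene rings are joined only through sp3 links (one CH2CH2 and three CH2), so nothing is fused and the skeleton has to be assembled around the crowded ring A. The target has no stereocentre, so any centre created on the way must be erased and none has to control another. The difficulties are regiochemical and steric: every open position of a 5-alkylresorcinol must receive a carbon substituent flanked by two ortho groups, and the two oxygens must end up different (O3 free, O5 methylated). The four phenols, the electron-rich ring A and the three doubly benzylic CH2 groups (latent quinone methides) will not tolerate strong oxidants or strong acids, so the free phenols should appear late. The enabling feature is that each substituent on C2, C4 and C6 is a para-substituted phenol, that is, the dehydrogenation product of a 4-(arylmethyl)cyclohex-2-enone, which in turn is the Robinson annulation product of a 3-arylpropanal arm on ring A with methyl vinyl ketone. Such an arm is an oxidised allyl group, and allyl groups can be placed at C4 by directed lithiation between the two oxygens and at C2 and C6 by Claisen rearrangement from O3.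

## Retrosynthesis

**22 to 21.** Only the O3–benzyl bond is cut. A benzyl ether on O3 is chosen because it must survive borane, a periodinane oxidant, amine and hydroxide base, and palladium with oxygen, and must then leave under neutral conditions that do not touch four phenols or the diarylmethane links. A free O3–H would lactolise with the neighbouring propanal arms and expose a fully substituted phenol to the oxidant. The forward step is a plain hydrogenolysis.

**21 to 20.** No skeletal bond is cut; each of the three pendant phenol rings is traced to a 4-substituted cyclohex-2-enone by adding back one molecule of H2. This turns three aromatic rings into rings that can be built by annulation. The neighbouring cut (the CH2–aryl bond, a Friedel–Crafts benzylation of ring A) would have to control the number and position of benzylations on a ring that competes with ring B. The forward step must dehydrogenate three enones in one molecule without harming ring A or the benzyl ether.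

**20 to 17 and 18 (key disconnection).** Six bonds are cut, two in each enone ring: the C4–C5 bond (Michael addition) and the C2=C3 bond (aldol condensation). Twelve carbons, three rings and three stereocentres are removed, leaving trialdehyde 17 and three molecules of methyl vinyl ketone 18. Cutting the ring A–CH2 or CH2–C4 bond instead would require a tris(halomethyl) or trimetalated hexasubstituted arene. The annulation takes its arms from allyl groups, which lithiation and sigmatropic shifts can place. The forward reaction must alkylate each aldehyde α-carbon once and close each ring through the tris(keto aldehyde) 19.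

**17 to 16 to 14.** No C–C bond is cut; each CH2CH2CHO arm is traced through the primary alcohol (triol 16) to an allyl group (14), via the trialkylborane 15. The forward steps need anti-Markovnikov hydration at three terminal alkenes and an oxidation that stops at the aldehyde.

**14 to 13.** Only the O3–benzyl bond changes. Phenol 13 already has all three allyl groups and the O5 methyl group, and its single hydroxyl is the one to be masked.

**13 to 12 to 11 to 10 to 9.** The ring A–allyl bonds at C6 and C2 are cut and each is traced to an allyl ether on O3. Phenol 13 comes from ether 12 by a para-Claisen shift and phenol 11 from ether 10 by an ortho shift; the ethers come from phenols 11 and 9 and allyl bromide 6. Claisen delivery is preferred to halogenation and cross-coupling because it is intramolecular, tolerates the crowding and has a forced course here. In 10 only C2 is a free ortho carbon; in 12 both ortho carbons are filled, so the allyl group must travel on to C6. Precursor 9 carries one allyl group instead of three, and every compound on the way is a single isomer.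

**9 to 8 to 5.** The C4–allyl bond is cut between ring A and its CH2. C4 lies between the two oxygens and is the one ring position that both activate for deprotonation. The allyl group therefore enters by directed lithiation of acetal 5 (aryllithium 7) and alkylation with 6; acid then frees phenol 9 from 8. Leaving C4 to a Claisen shift instead would give two ortho isomers in the first round. The forward step asks for lithiation at C4 only, in the presence of ring B and two benzylic CH2 groups.

**5 to 4 to 2 and 3; 2 to 1.** The central CH2–CH2 bond of the bibenzyl is cut as an alkene (stilbene 4) and made by Horner–Wadsworth–Emmons olefination of aldehyde 2 with phosphonate 3, followed by hydrogenation to 5. Aldehyde 2 is the methoxymethyl ether of 3-hydroxy-5-methoxybenzaldehyde 1. Starting from 1 supplies the O5 methyl group and a single free oxygen, so O3 and O5 are different from the first compound on and no statistical alkylation is needed.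

## Roads not taken

**Alternative 1: aryne insertion into a β-keto ester.** The cut is at the ring A C1–CH2 and C2–C(=O) bonds. Fluoride-induced elimination from silyl triflate A1 would give a short-lived aryne, which inserts into the C(α)–C(=O) bond of β-keto ester A2 (acyl-alkylation) to give keto ester A3.
- Merits: the methoxyl next to the aryne fixes the regiochemistry and the reaction is mild. The C2 ketone next to the O3 methoxyl could direct a chelation-controlled demethylation, which would settle the O3/O5 distinction as well as the chosen plan does with its starting aldehyde.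
- Weak points: A3 carries only one of the three benzyl units. C4 and C6 would need two later Friedel–Crafts reactions on a ring deactivated by the ketone or, after its reduction, in competition with other electron-rich rings. The acetate must be rebuilt into the arylethyl chain, the ketone deoxygenated, and A1 prepared in several steps.
- Comparison: its key step is the safer single reaction, but most of the substitution problem remains after it. In the chosen plan only dehydrogenation and debenzylation follow the key step.

**Alternative 2: biomimetic triketone fold.** The cut is the C1–C6 bond of ring A. Mild base would make the terminal α-methylene of triketone A4 attack the cinnamoyl carbonyl; dehydration and enolisation would give styrylresorcinol A5.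
- Merits: all six ring A substituents are in place when the ring forms, and the end-game (mono-methylation, then one hydrogenation of alkene and three benzyl ethers) would be shorter than the chosen one.
- Weak points: A4 has two tertiary α-carbons between three carbonyls, and its assembly needs repeated C-acylation and C-benzylation against O-alkylation. It can also close to pyranones or by oxa-Michael addition to the enone. The aldol must form a hexasubstituted ring at a hindered ketone. The two hydroxyls of A5 are equivalent, so the methylation is statistical.
- Comparison: alternative 2 is shorter after the ring closure. Against that, the chosen plan makes every bond to ring A by a reaction of predictable regiochemical course and carries the O3/O5 distinction from its first compound.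

**Alternative 3: threefold Grignard addition.** The cut is at the three CH–aryl bonds. Excess Grignard reagent A8 would add to the three formyl groups of trialdehyde A7 to give triscarbinol A9; one hydrogenolysis could then remove three benzylic hydroxyls and three benzyl ethers.
- Merits: A7 could come from resorcinol A6 by threefold formylation, so this road could be about half as long as the chosen one.
- Weak points: the third formyl group must enter a ring deactivated by two, with ring B competing. A8 first deprotonates both phenols of A7, and the resulting aryloxide–aldehyde conjugation makes the carbonyls poor electrophiles. The two ring A hydroxyls of A7 and A9 are equivalent, so O5 must be methylated statistically before the hydrogenolysis; afterwards it would be impossible beside three further phenols.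
- Comparison: in step count alternative 3 is clearly better. The chosen plan has to set against this that it needs no substitution of a deactivated ring, no addition to a deactivated carbonyl and no statistical O-alkylation.

Key step: step 13

## Route

Remark: aldehyde 1 and phosphonate 3 are taken as catalogue compounds.

Step 1
Reactants: 1 3-hydroxy-5-methoxybenzaldehyde
Product: 2 3-methoxy-5-(methoxymethoxy)benzaldehyde
Conditions: MOMCl, K2CO3, acetone, 0 °C to rt
Reagents that add atoms: chloromethyl methyl ether COCCl
Why: Williamson-type O-alkylation of the phenoxide; the methoxymethyl acetal protects O3 through the base and hydrogenation steps and later directs the lithiation of step 4.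

Step 2
Reactants: 2 3-methoxy-5-(methoxymethoxy)benzaldehyde; 3 diethyl (3-methoxybenzyl)phosphonate
Product: 4 (E)-1-methoxy-3-(methoxymethoxy)-5-[2-(3-methoxyphenyl)ethenyl]benzene
Conditions: KOtBu, THF, 0 °C to rt
Reagents that add atoms: none
Why: Horner–Wadsworth–Emmons olefination of an aromatic aldehyde with a benzylphosphonate anion, which should give the E-stilbene; the geometry is lost in step 3 in any case.

Step 3
Reactants: 4 (E)-1-methoxy-3-(methoxymethoxy)-5-[2-(3-methoxyphenyl)ethenyl]benzene
Product: 5 1-methoxy-3-(methoxymethoxy)-5-[2-(3-methoxyphenyl)ethyl]benzene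
Conditions: H2 (1 atm), 10% Pd/C, EtOAc, rt
Reagents that add atoms: none
Why: Catalytic hydrogenation should saturate the stilbene; the acetal and the aryl methyl ethers are not hydrogenolysed in a neutral solvent.

Step 4
Reactants: 5 1-methoxy-3-(methoxymethoxy)-5-[2-(3-methoxyphenyl)ethyl]benzene; 6 allyl bromide
Product: 8 1-methoxy-3-(methoxymethoxy)-5-[2-(3-methoxyphenyl)ethyl]-2-(prop-2-en-1-yl)benzene, via aryllithium 7 (not isolated)
Conditions: n-BuLi (1.2 equiv), THF, 0 °C; then CuBr·SMe2 (10 mol %), 6, −78 °C to rt
Reagents that add atoms: n-butyllithium [Li]CCCC (its lithium stays only in intermediate 7)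
Why: Directed ortho-metalation; the hydrogen on C4 lies between the methoxymethoxy and methoxy groups, whose joint coordination and inductive effect make it the kinetically most acidic site, well ahead of ring B and the benzylic CH2 groups. Copper-catalysed alkylation of aryllithium 7 with allyl bromide then forms the C4–allyl bond.

Step 5
Reactants: 8 1-methoxy-3-(methoxymethoxy)-5-[2-(3-methoxyphenyl)ethyl]-2-(prop-2-en-1-yl)benzene
Product: 9 3-methoxy-5-[2-(3-methoxyphenyl)ethyl]-2-(prop-2-en-1-yl)phenol
Conditions: 3 M aq HCl, MeOH, 50 °C
Reagents that add atoms: none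
Why: Acid-catalysed cleavage of the methoxymethyl acetal; dilute acid in methanol leaves the aryl methyl ethers alone and is too weak to add the phenol across the unactivated allyl group.

Step 6
Reactants: 9 3-methoxy-5-[2-(3-methoxyphenyl)ethyl]-2-(prop-2-en-1-yl)phenol; 6 allyl bromide
Product: 10 1-methoxy-5-[2-(3-methoxyphenyl)ethyl]-2-(prop-2-en-1-yl)-3-(prop-2-en-1-yloxy)benzene
Conditions: K2CO3, acetone, reflux
Reagents that add atoms: none
Why: Williamson etherification of the only phenol; carbonate in acetone favours O- over C-allylation.

Step 7
Reactants: 10 1-methoxy-5-[2-(3-methoxyphenyl)ethyl]-2-(prop-2-en-1-yl)-3-(prop-2-en-1-yloxy)benzene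
Product: 11 3-methoxy-5-[2-(3-methoxyphenyl)ethyl]-2,6-di(prop-2-en-1-yl)phenol
Conditions: N,N-diethylaniline, 200 °C, argon, sealed tube
Reagents that add atoms: none
Why: Aromatic Claisen rearrangement; C4 already carries an allyl group, so the [3,3] shift goes to the one free ortho carbon, C2, and enolisation restores the phenol. Any minor para shift to C6 would be harmless, because steps 8 and 9 would then fill C2 and reach the same 13.

Step 8
Reactants: 11 3-methoxy-5-[2-(3-methoxyphenyl)ethyl]-2,6-di(prop-2-en-1-yl)phenol; 6 allyl bromide
Product: 12 1-methoxy-5-[2-(3-methoxyphenyl)ethyl]-2,4-di(prop-2-en-1-yl)-3-(prop-2-en-1-yloxy)benzene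
Conditions: K2CO3, DMF, 60 °C
Reagents that add atoms: none
Why: Williamson etherification of the hindered 2,6-disubstituted phenol, helped by the dipolar aprotic solvent.

Step 9
Reactants: 12 1-methoxy-5-[2-(3-methoxyphenyl)ethyl]-2,4-di(prop-2-en-1-yl)-3-(prop-2-en-1-yloxy)benzene
Product: 13 3-methoxy-5-[2-(3-methoxyphenyl)ethyl]-2,4,6-tri(prop-2-en-1-yl)phenol
Conditions: N,N-diethylaniline, 200 °C, argon, sealed tube
Reagents that add atoms: none
Why: Para-Claisen rearrangement; with both ortho carbons allylated the ortho-dienone cannot enolise and passes an allyl group on to C6 by a Cope shift, after which enolisation restores the phenol.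

Step 10
Reactants: 13 3-methoxy-5-[2-(3-methoxyphenyl)ethyl]-2,4,6-tri(prop-2-en-1-yl)phenol
Product: 14 1-(benzyloxy)-3-methoxy-5-[2-(3-methoxyphenyl)ethyl]-2,4,6-tri(prop-2-en-1-yl)benzene
Conditions: BnBr, K2CO3, DMF, rt to 50 °C
Reagents that add atoms: benzyl bromide BrCc1ccccc1
Why: Williamson benzylation of the hindered phenol in a dipolar aprotic solvent; the benzyl ether masks O3 until the last step.

Step 11
Reactants: 14 1-(benzyloxy)-3-methoxy-5-[2-(3-methoxyphenyl)ethyl]-2,4,6-tri(prop-2-en-1-yl)benzene
Product: 16 3,3',3''-{2-(benzyloxy)-4-methoxy-6-[2-(3-methoxyphenyl)ethyl]benzene-1,3,5-triyl}tri(propan-1-ol), via tris(9-BBN) trialkylborane 15 (not isolated)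
Conditions: 9-BBN (4.5 equiv), THF, 0 °C to rt; then aq NaOH, 30% H2O2, 0 °C to rt
Reagents that add atoms: 9-borabicyclo[3.3.1]nonane (three equivalents; its atoms stay only in intermediate 15) B1C2CCCC1CCC2.B1C2CCCC1CCC2.B1C2CCCC1CCC2; hydrogen peroxide (three equivalents) OO.OO.OO
Why: Hydroboration–oxidation; the bulky dialkylborane places boron on the terminal carbon of each allyl group with very high selectivity, which matters when three arms must all come out right.

Step 12
Reactants: 16 3,3',3''-{2-(benzyloxy)-4-methoxy-6-[2-(3-methoxyphenyl)ethyl]benzene-1,3,5-triyl}tri(propan-1-ol)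
Product: 17 3,3',3''-{2-(benzyloxy)-4-methoxy-6-[2-(3-methoxyphenyl)ethyl]benzene-1,3,5-triyl}tripropanal
Conditions: Dess–Martin periodinane (3.6 equiv), CH2Cl2, 0 °C to rt
Reagents that add atoms: none
Why: Dess–Martin oxidation of primary alcohols stops at the aldehyde under neutral, non-aqueous conditions and leaves the aryl ethers alone; 17 should be used at once.

Step 13
Reactants: 17 3,3',3''-{2-(benzyloxy)-4-methoxy-6-[2-(3-methoxyphenyl)ethyl]benzene-1,3,5-triyl}tripropanal; 18 methyl vinyl ketone (three equivalents take part, one per arm)
Product: 20 4,4',4''-{[2-(benzyloxy)-4-methoxy-6-[2-(3-methoxyphenyl)ethyl]benzene-1,3,5-triyl]tris(methylene)}tris(cyclohex-2-en-1-one) (mixture of diastereomers), via tris(5-oxohexanal) Michael adduct 19 (not isolated)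
Conditions: 18 (6 equiv), pyrrolidine (0.6 equiv), THF, 0 °C to rt, slow addition of 17; volatiles removed; then aq KOH (0.3 equiv), THF–MeOH, rt
Reagents that add atoms: methyl vinyl ketone (two further equivalents beside 18) CC(=O)C=C.CC(=O)C=C
Why: Pyrrolidine condenses reversibly with each aldehyde of 17 to an E-enamine whose β-carbon adds to methyl vinyl ketone; hydrolysis returns the amine and leaves the tris(1,5-keto aldehyde) 19, and hydroxide then enolises each methyl ketone toward CH3, which attacks the neighbouring formyl group, and the aldol dehydrates to the conjugated enone. The closest known reaction type is the secondary-amine-catalysed Robinson annulation of α-unbranched aldehydes with methyl vinyl ketone to 4-substituted cyclohex-2-enones, here run on three remote arms of one molecule. Each of the three rings closes in the 6-(enolendo)-exo-trig mode, the only aldol closure of a 2-substituted 5-oxohexanal that avoids a four-membered ring. Each ring gains one stereocentre at C4 of the enone; the achiral amine and the distance between arms leave it uncontrolled, and no control is needed because all three centres become sp2 in step 14. The selectivity needed is one Michael addition per arm: after the first addition the α-carbon is tertiary and its enamine is trisubstituted and slow to form and react, so a second alkylation is disfavoured. Aldol reaction between arms of different molecules is held back by the excess enone and the slow addition of 17, and the excess enone is removed before the base is added so that the product enones are not alkylated further. The benzyl and methyl ethers are inert to amine and dilute hydroxide.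

Step 14
Reactants: 20 4,4',4''-{[2-(benzyloxy)-4-methoxy-6-[2-(3-methoxyphenyl)ethyl]benzene-1,3,5-triyl]tris(methylene)}tris(cyclohex-2-en-1-one)
Product: 21 4,4',4''-{[2-(benzyloxy)-4-methoxy-6-[2-(3-methoxyphenyl)ethyl]benzene-1,3,5-triyl]tris(methylene)}triphenol
Conditions: Pd(O2CCF3)2 (15 mol %), 2-(dimethylamino)pyridine (30 mol %), TsOH·H2O (60 mol %), O2 (1 atm), DMSO, 80 °C
Reagents that add atoms: none
Why: Palladium-catalysed aerobic dehydrogenation of cyclohexenones to phenols; a divalent palladium enolate forms at C6, β-hydride elimination gives the cyclohexa-2,5-dienone, and this tautomerises to the para-substituted phenol while oxygen reoxidises the metal. All diastereomers of 20 converge on the one achiral triphenol.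

Step 15
Reactants: 21 4,4',4''-{[2-(benzyloxy)-4-methoxy-6-[2-(3-methoxyphenyl)ethyl]benzene-1,3,5-triyl]tris(methylene)}triphenol
Product: 22 2,4,6-tris(4-hydroxybenzyl)-3-methoxy-5-[2-(3-methoxyphenyl)ethyl]phenol (CNP0285788.0)
Conditions: H2 (1 atm), 10% Pd/C, EtOAc–MeOH, rt
Reagents that add atoms: none
Why: Hydrogenolysis of the aryl benzyl ether under neutral conditions; diarylmethane C–C bonds, methyl ethers and phenols are not affected.

## Compound list

1 | 3-hydroxy-5-methoxybenzaldehyde | COc1cc(O)cc(C=O)c1 | starting material
2 | 3-methoxy-5-(methoxymethoxy)benzaldehyde | COCOc1cc(OC)cc(C=O)c1 | intermediate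
3 | diethyl (3-methoxybenzyl)phosphonate | CCOP(=O)(Cc1cccc(OC)c1)OCC | starting material
4 | (E)-1-methoxy-3-(methoxymethoxy)-5-[2-(3-methoxyphenyl)ethenyl]benzene | COCOc1cc(OC)cc(/C=C/c2cccc(OC)c2)c1 | intermediate
5 | 1-methoxy-3-(methoxymethoxy)-5-[2-(3-methoxyphenyl)ethyl]benzene | COCOc1cc(OC)cc(CCc2cccc(OC)c2)c1 | intermediate
6 | allyl bromide (3-bromoprop-1-ene) | C=CCBr | starting material
7 | {2-methoxy-6-(methoxymethoxy)-4-[2-(3-methoxyphenyl)ethyl]phenyl}lithium | [Li]c1c(OC)cc(CCc2cccc(OC)c2)cc1OCOC | intermediate
8 | 1-methoxy-3-(methoxymethoxy)-5-[2-(3-methoxyphenyl)ethyl]-2-(prop-2-en-1-yl)benzene | C=CCc1c(OC)cc(CCc2cccc(OC)c2)cc1OCOC | intermediate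
9 | 3-methoxy-5-[2-(3-methoxyphenyl)ethyl]-2-(prop-2-en-1-yl)phenol | C=CCc1c(O)cc(CCc2cccc(OC)c2)cc1OC | intermediate
10 | 1-methoxy-5-[2-(3-methoxyphenyl)ethyl]-2-(prop-2-en-1-yl)-3-(prop-2-en-1-yloxy)benzene | C=CCOc1cc(CCc2cccc(OC)c2)cc(OC)c1CC=C | intermediate
11 | 3-methoxy-5-[2-(3-methoxyphenyl)ethyl]-2,6-di(prop-2-en-1-yl)phenol | C=CCc1c(O)c(CC=C)c(CCc2cccc(OC)c2)cc1OC | intermediate
12 | 1-methoxy-5-[2-(3-methoxyphenyl)ethyl]-2,4-di(prop-2-en-1-yl)-3-(prop-2-en-1-yloxy)benzene | C=CCOc1c(CC=C)c(CCc2cccc(OC)c2)cc(OC)c1CC=C | intermediate
13 | 3-methoxy-5-[2-(3-methoxyphenyl)ethyl]-2,4,6-tri(prop-2-en-1-yl)phenol | COc1cccc(CCc2c(CC=C)c(O)c(CC=C)c(OC)c2CC=C)c1 | intermediate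
14 | 1-(benzyloxy)-3-methoxy-5-[2-(3-methoxyphenyl)ethyl]-2,4,6-tri(prop-2-en-1-yl)benzene | COc1cccc(CCc2c(CC=C)c(OCc3ccccc3)c(CC=C)c(OC)c2CC=C)c1 | intermediate
15 | 9,9',9''-{[2-(benzyloxy)-4-methoxy-6-[2-(3-methoxyphenyl)ethyl]benzene-1,3,5-triyl]tri(propane-3,1-diyl)}tris(9-borabicyclo[3.3.1]nonane) | COc1cccc(CCc2c(CCCB3C4CCCC3CCC4)c(OCc3ccccc3)c(CCCB3C4CCCC3CCC4)c(OC)c2CCCB2C3CCCC2CCC3)c1 | intermediate
16 | 3,3',3''-{2-(benzyloxy)-4-methoxy-6-[2-(3-methoxyphenyl)ethyl]benzene-1,3,5-triyl}tri(propan-1-ol) | COc1cccc(CCc2c(CCCO)c(OCc3ccccc3)c(CCCO)c(OC)c2CCCO)c1 | intermediate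
17 | 3,3',3''-{2-(benzyloxy)-4-methoxy-6-[2-(3-methoxyphenyl)ethyl]benzene-1,3,5-triyl}tripropanal | COc1cccc(CCc2c(CCC=O)c(OCc3ccccc3)c(CCC=O)c(OC)c2CCC=O)c1 | intermediate
18 | methyl vinyl ketone (but-3-en-2-one) | CC(=O)C=C | starting material
19 | 2,2',2''-{[2-(benzyloxy)-4-methoxy-6-[2-(3-methoxyphenyl)ethyl]benzene-1,3,5-triyl]tris(methylene)}tris(5-oxohexanal), mixture of diastereomers | COc1cccc(CCc2c(CC(C=O)CCC(C)=O)c(OCc3ccccc3)c(CC(C=O)CCC(C)=O)c(OC)c2CC(C=O)CCC(C)=O)c1 | intermediate
20 | 4,4',4''-{[2-(benzyloxy)-4-methoxy-6-[2-(3-methoxyphenyl)ethyl]benzene-1,3,5-triyl]tris(methylene)}tris(cyclohex-2-en-1-one), mixture of diastereomers at the three ring C4 centres | COc1cccc(CCc2c(CC3C=CC(=O)CC3)c(OCc3ccccc3)c(CC3C=CC(=O)CC3)c(OC)c2CC2C=CC(=O)CC2)c1 | intermediate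
21 | 4,4',4''-{[2-(benzyloxy)-4-methoxy-6-[2-(3-methoxyphenyl)ethyl]benzene-1,3,5-triyl]tris(methylene)}triphenol | COc1cccc(CCc2c(Cc3ccc(O)cc3)c(OCc3ccccc3)c(Cc3ccc(O)cc3)c(OC)c2Cc2ccc(O)cc2)c1 | intermediate
22 | 2,4,6-tris(4-hydroxybenzyl)-3-methoxy-5-[2-(3-methoxyphenyl)ethyl]phenol | COc1cccc(CCc2c(Cc3ccc(O)cc3)c(O)c(Cc3ccc(O)cc3)c(OC)c2Cc2ccc(O)cc2)c1 | target

## Step count and least certain steps

Total: 15 steps. Longest linear sequence: 15 steps (1 to 22; the route is linear).

**Step 13 (key step).** The most likely failure is aldol condensation between formyl arms of different molecules under the amine, giving oligomers. A second risk is incomplete annulation, which would leave one or two arms at the keto aldehyde stage and give a statistical mixture. Pyrrolidine can also be tied up by conjugate addition to the enone. The fallback sets out from 17 and is a stoichiometric Stork enamine annulation. Compound 17 is condensed with pyrrolidine (3.3 equiv, K2CO3, toluene) to the tris(enamine) 1,1',1''-{[2-(benzyloxy)-4-methoxy-6-[2-(3-methoxyphenyl)ethyl]benzene-1,3,5-triyl]tris[(1E)-prop-1-ene-3,1-diyl]}tripyrrolidine F1. F1 is freed of excess amine and treated with 18 in the absence of any free aldehyde. Hot aqueous AcOH–NaOAc then hydrolyses the adducts and closes the rings through 19. The fallback returns to the route at 20.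

**Step 14.** The most likely failure is stalling after one or two rings, because the catalyst aggregates to inactive metal or is bound by the phenols already formed; the partly aromatised mixtures would be hard to separate. The fallback sets out from 20 and replaces the catalytic aerobic process by a stepwise stoichiometric one. Kinetic deprotonation at the α'-methylene of each enone (LiN(i-Pr)2, THF, −78 °C) and O-silylation with Me3SiCl should give the tris(cross-conjugated silyl dienol ether) 1-(benzyloxy)-3-methoxy-5-[2-(3-methoxyphenyl)ethyl]-2,4,6-tris{[4-(trimethylsilyloxy)cyclohexa-2,4-dien-1-yl]methyl}benzene F2. Saegusa–Ito oxidation of F2 with Pd(OAc)2 (3.3 equiv, MeCN, rt) should give the cyclohexa-2,5-dienones, which tautomerise to the phenols. The fallback returns at 21.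

**Step 9.** The Cope terminus C6 is flanked by the methoxyl and the arylethyl chain, so the blocked ortho-dienone may be diverted before it passes its allyl group on. It can undergo an intramolecular Diels–Alder reaction between its diene and one of its geminal allyl groups, or lose the allyl group by homolysis. The fallback sets out from 5, installs all three allyl groups by cross-coupling and so bypasses steps 4 to 9. Acidic methanol (HCl, MeOH, 50 °C) should free 3-methoxy-5-[2-(3-methoxyphenyl)ethyl]phenol F3 from 5. Iodination of F3 (I2, NaHCO3, THF–H2O, 0 °C to rt; the phenol ring is far more reactive than ring B) should give 2,4,6-triiodo-3-methoxy-5-[2-(3-methoxyphenyl)ethyl]phenol F4. Threefold Stille coupling of F4 (allyltributylstannane, Pd(PPh3)4, DMF, 90 °C) returns to the route at 13.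

**Step 4.** The most likely failure lies in the alkylation stage: lithium–bromine exchange between 7 and allyl bromide and Wurtz-type homocoupling would consume the aryllithium before it is allylated. A small excess of n-BuLi could also metalate ring B next to its methoxyl. The fallback sets out from 5 and separates metalation from C–C bond formation. Lithiation as in step 4 and quenching of 7 with I2 (THF, −78 °C) should give 2-iodo-1-methoxy-3-(methoxymethoxy)-5-[2-(3-methoxyphenyl)ethyl]benzene F5, which can be purified from any misdirected material. Stille coupling of F5 (allyltributylstannane, Pd(PPh3)4, DMF, 90 °C) returns to the route at 8. Should the lithiation itself prove unselective, the fallback given for step 9 avoids it altogether.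

## Further compounds

F1 | step 13 | 1,1',1''-{[2-(benzyloxy)-4-methoxy-6-[2-(3-methoxyphenyl)ethyl]benzene-1,3,5-triyl]tris[(1E)-prop-1-ene-3,1-diyl]}tripyrrolidine | COc1cccc(CCc2c(C/C=C/N3CCCC3)c(OCc3ccccc3)c(C/C=C/N3CCCC3)c(OC)c2C/C=C/N2CCCC2)c1
F2 | step 14 | 1-(benzyloxy)-3-methoxy-5-[2-(3-methoxyphenyl)ethyl]-2,4,6-tris{[4-(trimethylsilyloxy)cyclohexa-2,4-dien-1-yl]methyl}benzene, mixture of diastereomers | COc1cccc(CCc2c(CC3C=CC(O[Si](C)(C)C)=CC3)c(OCc3ccccc3)c(CC3C=CC(O[Si](C)(C)C)=CC3)c(OC)c2CC2C=CC(O[Si](C)(C)C)=CC2)c1
F3 | step 9 | 3-methoxy-5-[2-(3-methoxyphenyl)ethyl]phenol | COc1cccc(CCc2cc(O)cc(OC)c2)c1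
F4 | step 9 | 2,4,6-triiodo-3-methoxy-5-[2-(3-methoxyphenyl)ethyl]phenol | COc1cccc(CCc2c(I)c(O)c(I)c(OC)c2I)c1
F5 | step 4 | 2-iodo-1-methoxy-3-(methoxymethoxy)-5-[2-(3-methoxyphenyl)ethyl]benzene | COCOc1cc(CCc2cccc(OC)c2)cc(OC)c1I
A1 | alternative 1 | 3,5-dimethoxy-2-(trimethylsilyl)phenyl trifluoromethanesulfonate | COc1cc(OC)c([Si](C)(C)C)c(OS(=O)(=O)C(F)(F)F)c1
A2 | alternative 1 | methyl 3-[4-(benzyloxy)phenyl]-3-oxopropanoate | COC(=O)CC(=O)c1ccc(OCc2ccccc2)cc1
A3 | alternative 1 | methyl 2-[2-(4-benzyloxybenzoyl)-3,5-dimethoxyphenyl]acetate | COC(=O)Cc1cc(OC)cc(OC)c1C(=O)c1ccc(OCc2ccccc2)cc1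
A4 | alternative 2 | (1E)-4,6-bis[4-(benzyloxy)benzyl]-9-[4-(benzyloxy)phenyl]-1-(3-methoxyphenyl)non-1-ene-3,5,7-trione, mixture of diastereomers and enol tautomers | COc1cccc(/C=C/C(=O)C(Cc2ccc(OCc3ccccc3)cc2)C(=O)C(Cc2ccc(OCc3ccccc3)cc2)C(=O)CCc2ccc(OCc3ccccc3)cc2)c1
A5 | alternative 2 | 2,4,6-tris(4-benzyloxybenzyl)-5-[(E)-2-(3-methoxyphenyl)ethenyl]benzene-1,3-diol | COc1cccc(/C=C/c2c(Cc3ccc(OCc4ccccc4)cc3)c(O)c(Cc3ccc(OCc4ccccc4)cc3)c(O)c2Cc2ccc(OCc3ccccc3)cc2)c1
A6 | alternative 3 | 5-[2-(3-methoxyphenyl)ethyl]benzene-1,3-diol | COc1cccc(CCc2cc(O)cc(O)c2)c1
A7 | alternative 3 | 2,4-dihydroxy-6-[2-(3-methoxyphenyl)ethyl]benzene-1,3,5-tricarbaldehyde | COc1cccc(CCc2c(C=O)c(O)c(C=O)c(O)c2C=O)c1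
A8 | alternative 3 | [4-(benzyloxy)phenyl]magnesium bromide | Br[Mg]c1ccc(OCc2ccccc2)cc1
A9 | alternative 3 | 2,4,6-tris{[4-(benzyloxy)phenyl](hydroxy)methyl}-5-[2-(3-methoxyphenyl)ethyl]benzene-1,3-diol, mixture of carbinol diastereomers | COc1cccc(CCc2c(C(O)c3ccc(OCc4ccccc4)cc3)c(O)c(C(O)c3ccc(OCc4ccccc4)cc3)c(O)c2C(O)c2ccc(OCc3ccccc3)cc2)c1
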